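Start with the exits. Starting material and partner give intermediate A, which can leave in two ways. On its own it turns into intermediate C, which partner carries on to target. With partner it becomes intermediate B, which falls to side product A.

| flask | starting material | partner | remark | time |
|---|---|---|---|---|
| south-east | 0.13 M | 3 equiv | run made earlier |  |
| south | 0.13 M | 4.2 equiv | run made earlier |  |
| north-east | 0.13 M | 6.6 equiv | run made earlier |  |
| north | 0.26 M | 3 equiv | run made earlier |  |
| ochre | 0.13 M | 3.00 equiv (fed, over 9.60 d) | all but partner at the start; partner goes in evenly over 9.60 d, the run ends at 12 d | 12 d |
| amber | 0.13 M (fed, over 9.60 d) | 3.00 equiv | a stirred flask in which starting material is dosed at a steady rate over 9.60 d without added volume, worked up at 12 d | 12 d |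
| blue | 0.13 M | 3.00 equiv | a single well-mixed tank run continuously and read at steady state, 12 d in it on average |  |
| grey | 0.13 M | 3.00 equiv | everything together in a closed stirred flask, run for 12 d | 12 d |

| run | time / d | target / % |
|---|---|---|
| south-east | 1.04 | 1 |
| south-east | 3.00 | 12 |
| south-east | 6.00 | 19 |
| south-east | 8.00 | 23 |
| south-east | 12.0 | 23 |
| south | 0.625 | 1 |
| south | 1.67 | 5 |
| south | 3.00 | 14 |
| south | 5.00 | 15 |
| south | 8.00 | 19 |
| north-east | 0.625 | 1 |
| north-east | 1.67 | 3 |
| north-east | 3.00 | 9 |
| north-east | 5.00 | 9 |
| north-east | 8.00 | 11 |
| north | 0.625 | 1 |
| north | 1.67 | 6 |
| north | 3.00 | 9 |
| north | 5.00 | 15 |
| north | 8.00 | 14 |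

(scatter of a reading: 2 percentage points)

- the set-up with the highest amount of target at the outlet or at the end, in percent of the starting material put in ("none" if the first two lie within 2 percentage points) (ochre / amber / blue / grey / none)
- amount of target at the outlet or at the end, in percent of the starting material put in, ochre
- amount of target at the outlet or at the end, in percent of the starting material put in, amber
- amount of target at the outlet or at the end, in percent of the starting material put in, blue
- amount of target at the outlet or at the end, in percent of the starting material put in, grey

- in percentages every species weighs as the starting material in it: one side product B counts as two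
- the stated concentrations are those of everything mixed, before any reaction; amounts are the same in each set-up
- the earlier runs were read with a standard deviation of 2 percentage points
- on the list of suspects stand: partner + intermediate C -> target; starting material + target -> side product B; intermediate B -> side product A; starting material + partner -> intermediate A; partner + intermediate A <-> intermediate B; intermediate A -> intermediate C
- the feed brings no volume worth counting
- the earlier runs were made in a closed, stirred flask

The wasteful exit should speed up with partner, and the plateaus agree: 23 % at 3 equiv, 19 % at 4.2 equiv, 11 % at 6.6 equiv. Either route costs two partners per starting material, so at 3.00 equiv starting material is the limiting reagent.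

The north-east run changes its partner level least, with a mean near 0.728 M. Its plateau gives

branch level = 0.0900 M,

the partner concentration at which intermediate A leaves by both exits at the same rate.

In grey the wasteful exit starts at 4.33 times the useful one and ends at 1.44 times it, a slowing by a factor of 3.00 as partner is consumed. Integrating the useful share over conversion, with b the branch level, p the starting partner and c the starting material charge, and taking partner to fall by two per starting material converted, gives an estimate of the yield:

estimate = (b / 2c) · ln[(b + p) / (b + p − 2c)]

grey: 27.0 %

I expect grey between the reading of 23 % and that estimate. Ochre's wasteful exit starts from no partner, so I put ochre above that estimate. Amber and blue I leave outside this reckoning.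

The forecast, reasoning that “Ochre keeps partner low”, named ochre best, with 33 % there, 22 % in amber, 20 % in blue and 24 % in grey.

The flasks give 28.5 % in ochre, 16.2 % in amber, 13.9 % in blue and 25.5 % in grey, so ochre is best.

    partner + intermediate C → target (k = 0.233 /M/h)
    starting material + target → side product B (k = 0.0815 /M/h)
    intermediate B → side product A (k = 0.0147 /h)
    starting material + partner → intermediate A (k = 0.101 /M/h)
    partner + intermediate A ⇌ intermediate B (K = 99.9 /M, k = 0.0734 /M/h)
    intermediate A → intermediate C (k = 0.00633 /h)

Amber's last dose enters 2.40 d before the end, shorter than the 4.6 d half-life of intermediate A through its turning into intermediate C alone. At 12.0 d amber holds 11.4 % intermediate A and 13.7 % intermediate B, and at 120 d its target stands at 23.9 %, under grey's estimate of 27.0 %. For amber's neighbour charged with 0.52 M starting material, the same branch level gives an estimate of 8.61 %, and that flask stands at 6.98 %.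

(The earlier runs and the new flask come from a simulation with made-up constants; scatter was added.)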